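## Structural features

The target 21 is a diaryl ether. Ring A is a 1,2,4-trisubstituted phenol (OH at C1, aryloxy at C2, side chain at C4). Ring B is a catechol whose C3 carries the bridging oxygen and whose C5 carries the second side chain. Both side chains are the same C15 unit, a (6E)-3,7,11-trimethyldodeca-1,6,10-trien-3-yl group bound through C3. Each ring therefore bears an all-carbon quaternary benzylic stereocentre carrying methyl, vinyl, aryl and a (3E)-4,8-dimethylnona-3,7-dienyl chain. The centre on ring A is R and the one on ring B is S; they are constitutionally alike, opposite in sense, and separated by the whole diaryl ether, so neither can direct the other (a pseudo-meso pair). Fragile elements are the six C=C bonds (two vinyl groups and four trisubstituted alkenes, open to acid-induced cation–olefin cyclisation, electrophilic halogen and hydrogenation), the E geometry at C6=C7 of each arm, and the air-sensitive catechol. No ring has to be built; the real difficulty is the pair of remote quaternary centres of opposite configuration, together with a diaryl ether bond flanked by oxygen on both rings. The key step exploits the fact that each quaternary carbon is benzylic and carries a CH3 group: it maps onto the carbinol carbon of a 1-arylethanol, the C(quaternary)–CH2 bond to the terpene chain is made by a 1,2-shift from boron, and the C–B bond left behind later becomes the C–vinyl bond.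

## Logic of the disconnections

21 to 20. The three phenolic O–H bonds are traced back to O–Si bonds. Free phenols would quench organolithium reagents and the catechol oxidises easily, so they stay masked to the end. Silicon is chosen because fluoride is the one deprotection that leaves six alkenes alone. The forward step must keep the liberated phenoxides protonated.

20 to 17. Both C(quaternary)–C(vinyl) bonds are cut and replaced by C–B bonds. This turns each quaternary carbon into a tertiary boronic ester, the natural product of a 1,2-metallate shift. The forward step must transfer vinyl from boron to carbon with retention, twice, at hindered centres, without iodine touching the trisubstituted alkenes.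

17 to 14 and two molecules of 3. Both C(quaternary)–CH2 bonds are cut. Each centre falls back to a secondary benzylic carbamate whose configuration is independent of the other, so the R/S pair can be preset site by site. This is the largest simplification of the plan: two stereocentres and two skeletal bonds in one operation, with the whole C11 chain delivered intact. The forward step must lithiate both benzylic positions completely and transfer configuration fully. The stereochemical course was checked: the R carbinol on ring A leads to the R boronate and the R centre of 21, and the S carbinol on ring B leads to S and S. The descriptors stay the same although the ligand sets change, and no structure needed correction.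

3 to 1 and 2. The C1–C2 bond of the dienyl chain is cut, so the E alkene is taken from the terpene pool and only one CH2–B unit is added. The forward step must substitute at the primary allylic carbon without allylic transposition.

14 to 13 to 12. The ring B carbamate C–O(acyl) bond and then the carbinol C–H bond are cut, leading to a methyl ketone. The S centre is set by a reagent-controlled reduction; the distant ring A centre exerts no influence, so catalyst control must be high.

12 to 10. The C(acyl)–CH3 bond of the ring B ketone is cut to an ester. The ester is the device that keeps the two carbonyl groups distinct, so that mirror-image catalysts can be applied in turn. The forward step must stop at the ketone.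

10 to 9 to 8. The same carbamate/carbinol cuts on ring A lead to its methyl ketone, reduced with the catalyst of opposite hand while the ester is inert.

8 to 7 to 6. The O–Si bonds are exchanged for O–CH3 bonds by way of the free triphenol. Silyl ethers cannot pass through a base-mediated copper etherification, because they would cleave and shift between neighbouring oxygens. Methyl ethers can, and their harsh removal is placed where neither alkene nor stereocentre exists.

6 to 4 and 5. The diaryl ether C–O bond is cut on the ring B side, giving a phenol and an aryl bromide that are both purchasable with the full oxygen pattern. The forward step must join two ortho-substituted partners.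

## Other disconnections considered

Alternative 1: The cut goes through ring A. The C4–C5 and C2=C3 bonds of a cyclohexenone precursor are broken, leading back to the β-quaternary aldehyde A2 (ring A arm, stereocentre already present) and the aryloxymethyl vinyl ketone A3, which carries the finished ring B arm. Forward, A2 is activated as a secondary-amine enamine and adds to the enone of A3; the 1,5-keto aldehyde then closes by aldol condensation to the 2-aryloxy-4-alkylcyclohexenone A1. Dehydrogenation to the phenol and acetal removal would complete the target.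
- In its favour: the diaryl ether oxygen is attached by a plain phenoxide alkylation, so the crowded copper coupling of step 2 disappears. The extra ring CH centre of A1 needs no control, because aromatisation erases it.
- Against it: the annulation creates neither quaternary centre, so A2 and the arm of A3 each need their own enantioselective synthesis. The Michael donor is a neopentyl-type enamine next to a quaternary carbon, and A3 is a polymerisation-prone enone. The dehydrogenation must spare six alkenes, and the acetals must come off with acid beside a polyene.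
- Comparison: on structure the alternative is the better plan for the C–O bond and the equal of the chosen plan in fixing the ring A oxygen pattern. On mechanism the enamine Michael/aldol sequence is sound but sterically strained here, whereas the chosen plan makes both stereocentres in one stereospecific operation from carbinols set by catalytic ketone reduction. On step economy it is worse: two separate quaternary-centre syntheses precede the annulation and an oxidation follows it.

Alternative 2: The cut is the C5–C6 bond (CH2–CH=) of each arm. It leads back to the bis(redox-active ester) A5, a diaryl ether whose two quaternary centres carry a propionate stub, and to two molecules of the E-alkenyl iodide A6. Forward, cathodic reduction under nickel–bipyridine catalysis turns each ester into a primary alkyl radical by loss of CO2 and couples it with A6. This gives the tris(methoxymethyl) ether A4, from which the acetals are removed.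
- In its favour: the radical site is two carbons from the quaternary centre, so no stereocentre is at risk. The E geometry is bought with A6 and transferred with retention. No organolithium reagent meets the advanced intermediate, and different tails could be attached late.
- Against it: the real problem, two quaternary centres of opposite configuration, is only moved back into A5. A5 would most plausibly be made by the same carbamate–boron chemistry with a three-carbon boronate, followed by oxidation-state changes and ester activation. Both sites must couple, with radical reduction or dimerisation as competing paths. The final acetal cleavage needs acid beside six alkenes, whereas the chosen plan ends with buffered fluoride.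
- Comparison: on structure the two plans are equal in closing no ring and in joining a diaryl ether core to two terpene pieces. On mechanism the alternative is the better in functional-group tolerance and in separating alkene geometry from the stereocentres, but it sets no stereocentre. On step economy it is worse, since the tail arrives in a separate operation after the quaternary centres rather than in the step that creates them.

Alternative 3: The cut dismantles ring B into the α-diazo enone A8, which carries the ring B arm, and the ring A aryl ethynyl ether A9. Forward, irradiation of A8 triggers a Wolff rearrangement. The ketene so formed adds to the alkyne of A9, and on heating the four-membered ring opens (4π) and recloses (6π) to the 3-aryloxy-5-alkylphenol A7.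
- In its favour: the relative positions of hydroxyl, aryloxy and arm on ring B follow from the pericyclic cascade with no regiochemical choice. The ether oxygen is introduced as an alkynyl ether rather than by coupling at a flanked carbon, and the plan is convergent.
- Against it: A7 lacks the ring B oxygen at C2, between the hydroxyl and the aryloxy group. A further regioselective hydroxylation is needed and must compete with ring A positions activated by the acetal. A9 is a thermally labile ynol ether. Ultraviolet light and a ketene are brought together with six alkenes, which invites intramolecular ketene–alkene cycloaddition. Both quaternary centres must again be made beforehand, one in each fragment.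
- Comparison: on structure the alternative is the better in building the ring B substitution pattern from acyclic pieces and the equal in convergence, but it stops one oxygen short. On mechanism the cascade is reliable for simple partners but less tolerant of the polyene arms than the low-temperature ionic chemistry of the chosen plan. On step economy it is worse, because of the preparation of A8 and A9, the extra hydroxylation and the separate stereocentre syntheses.

Key step: step 10

Remarks on the chemistry:
- Abbreviations: TIPS = tri(propan-2-yl)silyl, pin = pinacolato, Cb = N,N-di(propan-2-yl)carbamoyl.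
- Equivalents in steps 10 to 12 are per molecule of diaryl ether.
- Silyl ethers are assumed not to survive a base-mediated copper etherification. The ether bond is therefore made on methyl ethers, and the silyl groups are installed at the keto ester stage.
- The enantiomeric purity of 9 and 13 fixes the diastereomeric purity of everything that follows, and should be checked at those two stages.

## Route

Step 1
Reactants: 1 geranyl bromide [(2E)-1-bromo-3,7-dimethylocta-2,6-diene]; 2 2,2'-methylenebis(4,4,5,5-tetramethyl-1,3,2-dioxaborolane)
Product: 3 2-[(3E)-4,8-dimethylnona-3,7-dien-1-yl]-4,4,5,5-tetramethyl-1,3,2-dioxaborolane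
Conditions: 2 (1.5 equiv), NaOtBu (2.5 equiv), THF, 0 °C, 15 min; then 1, 0 °C → rt
Reagents that add atoms: none
Why: Deborylative alkylation of a geminal bis(boronate): tert-butoxide attacks one boron of 2 and releases a boron-stabilised carbanion, which displaces the primary allylic bromide of 1 by SN2; the 2,3-alkene of 1 is not involved, so its E geometry is carried into 3.

Step 2
Reactants: 4 1-(3-hydroxy-4-methoxyphenyl)ethan-1-one; 5 methyl 3-bromo-4,5-dimethoxybenzoate
Product: 6 methyl 3-(5-acetyl-2-methoxyphenoxy)-4,5-dimethoxybenzoate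
Conditions: CuI (10 mol %), picolinic acid (20 mol %), K3PO4 (2 equiv), DMSO, 90 °C, Ar (4 in 1.2 equiv)
Reagents that add atoms: none
Why: Ullmann-type C–O coupling at monovalent copper; the picolinic acid ligand is suited to ortho-substituted phenols and ortho-substituted aryl bromides, phosphate in dry DMSO should leave the methyl ester and the acetyl group in place, and methyl ethers neither cleave nor migrate under base.

Step 3
Reactants: 6 methyl 3-(5-acetyl-2-methoxyphenoxy)-4,5-dimethoxybenzoate
Product: 7 methyl 3-(5-acetyl-2-hydroxyphenoxy)-4,5-dihydroxybenzoate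
Conditions: BBr3 (7 equiv), CH2Cl2, −78 → 0 °C; MeOH, then aqueous work-up
Reagents that add atoms: none
Why: Lewis acid-mediated cleavage of aryl methyl ethers; the diaryl ether is inert to BBr3, no alkene or stereocentre is present yet, and the methanol quench should return any carboxylic acid to the methyl ester.

Step 4
Reactants: 7 methyl 3-(5-acetyl-2-hydroxyphenoxy)-4,5-dihydroxybenzoate
Product: 8 methyl 3-[5-acetyl-2-(TIPS-oxy)phenoxy]-4,5-bis(TIPS-oxy)benzoate
Conditions: TIPSCl (4.5 equiv), imidazole (9 equiv), DMAP (cat.), DMF, 40 °C
Reagents that add atoms: chlorotri(propan-2-yl)silane, CC(C)[Si](Cl)(C(C)C)C(C)C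
Why: Phenol silylation through the N-silylimidazolium; these conditions do not enolise the ketone, and the bulky silyl ethers later neither direct ring lithiation nor undergo oxygen-to-carbon silyl shifts.

Step 5
Reactants: 8 methyl 3-[5-acetyl-2-(TIPS-oxy)phenoxy]-4,5-bis(TIPS-oxy)benzoate
Product: 9 methyl 3-{5-[(1R)-1-hydroxyethyl]-2-(TIPS-oxy)phenoxy}-4,5-bis(TIPS-oxy)benzoate
Conditions: (S)-Me-CBS [(3aS)-1-methyl-3,3-diphenyltetrahydro-1H,3H-pyrrolo[1,2-c][1,3,2]oxazaborole] (0.2 equiv), BH3·SMe2 (1.0 equiv), THF, −20 °C; MeOH
Reagents that add atoms: none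
Why: Corey–Bakshi–Shibata reduction; the oxazaborolidine–borane complex binds the ketone with the aryl group in the open position and delivers hydride to the Si face, which should give the R carbinol, while the methyl ester is not reduced by borane at this temperature.

Step 6
Reactants: 9 methyl 3-{5-[(1R)-1-hydroxyethyl]-2-(TIPS-oxy)phenoxy}-4,5-bis(TIPS-oxy)benzoate
Product: 10 methyl 3-{5-[(1R)-1-(Cb-oxy)ethyl]-2-(TIPS-oxy)phenoxy}-4,5-bis(TIPS-oxy)benzoate
Conditions: iPr2NCOCl (1.5 equiv), Et3N (2 equiv), DMAP (0.1 equiv), CH2Cl2, reflux
Reagents that add atoms: N,N-di(propan-2-yl)carbamoyl chloride, CC(C)N(C(C)C)C(Cl)=O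
Why: O-Carbamoylation of a secondary alcohol; the C–O bond at the stereocentre is not broken, so the R configuration is retained, and the hindered carbamate is the directing and leaving group needed in step 10.

Step 7
Reactants: 10 methyl 3-{5-[(1R)-1-(Cb-oxy)ethyl]-2-(TIPS-oxy)phenoxy}-4,5-bis(TIPS-oxy)benzoate
Product: 12 (1R)-1-{3-[5-acetyl-2,3-bis(TIPS-oxy)phenoxy]-4-(TIPS-oxy)phenyl}ethyl N,N-di(propan-2-yl)carbamate, via ring B N-methoxy-N-methylamide 11 (not isolated)
Conditions: MeNH(OMe)·HCl (1.5 equiv), i-PrMgCl (3 equiv), THF, −20 → 0 °C; then MeMgBr (3 equiv), 0 °C → rt; aq. NH4Cl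
Reagents that add atoms: methylmagnesium bromide, C[Mg]Br
Why: One-pot ester-to-ketone conversion through a Weinreb amide: the chloromagnesium amide turns the ester into 11, whose chelated adduct with MeMgBr collapses only on quench, which prevents over-addition; the diisopropylcarbamate and the aryl silyl ethers are inert to Grignard reagents at this temperature.

Step 8
Reactants: 12 (1R)-1-{3-[5-acetyl-2,3-bis(TIPS-oxy)phenoxy]-4-(TIPS-oxy)phenyl}ethyl N,N-di(propan-2-yl)carbamate
Product: 13 (1R)-1-{3-[5-[(1S)-1-hydroxyethyl]-2,3-bis(TIPS-oxy)phenoxy]-4-(TIPS-oxy)phenyl}ethyl N,N-di(propan-2-yl)carbamate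
Conditions: (R)-Me-CBS [(3aR)-1-methyl-3,3-diphenyltetrahydro-1H,3H-pyrrolo[1,2-c][1,3,2]oxazaborole] (0.2 equiv), BH3·SMe2 (1.0 equiv), THF, −20 °C; MeOH
Reagents that add atoms: none
Why: Corey–Bakshi–Shibata reduction with the mirror-image catalyst, hydride now reaching the Re face to give the S carbinol; the ring A centre is too remote to influence the outcome, so the result is under reagent control, and the carbamate is not reduced.

Step 9
Reactants: 13 (1R)-1-{3-[5-[(1S)-1-hydroxyethyl]-2,3-bis(TIPS-oxy)phenoxy]-4-(TIPS-oxy)phenyl}ethyl N,N-di(propan-2-yl)carbamate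
Product: 14 (1R)-1-{3-[5-[(1S)-1-(Cb-oxy)ethyl]-2,3-bis(TIPS-oxy)phenoxy]-4-(TIPS-oxy)phenyl}ethyl N,N-di(propan-2-yl)carbamate (biscarbamate, R on ring A, S on ring B)
Conditions: iPr2NCOCl (1.5 equiv), Et3N (2 equiv), DMAP (0.1 equiv), CH2Cl2, reflux
Reagents that add atoms: N,N-di(propan-2-yl)carbamoyl chloride, CC(C)N(C(C)C)C(Cl)=O
Why: O-Carbamoylation as in step 6, with retention at the S carbinol carbon; 14 now carries both leaving groups and both preset configurations.

Step 10
Reactants: 14 biscarbamate (R on ring A, S on ring B); 3 2-[(3E)-4,8-dimethylnona-3,7-dien-1-yl]-4,4,5,5-tetramethyl-1,3,2-dioxaborolane (two molecules)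
Product: 17 diaryl ether bis(tertiary pinacol boronate): 2-[(2R,5E)-6,10-dimethyl-2-(pinB)undeca-5,9-dien-2-yl] on ring A and 2-[(2S,5E)-6,10-dimethyl-2-(pinB)undeca-5,9-dien-2-yl] on ring B of the tris(TIPS) diaryl ether, via dilithiated biscarbamate 15 (not isolated), via dilithium bis(boronate) complex 16 (not isolated)
Conditions: s-BuLi (2.6 equiv), Et2O, −78 °C, 1 h; 3 (3.0 equiv), −78 °C, 2 h; then −78 °C → rt, 16 h
Reagents that add atoms: none
Why: Each benzylic C–H next to a carbamate oxygen is removed by s-BuLi in a carbonyl-directed deprotonation, giving 15, whose tertiary benzylic C–Li centres are held by the carbamate carbonyl and keep their configuration at −78 °C in ether. Boronic ester 3 then adds at each C–Li bond with retention to give 16, and on warming the dienyl chain shifts from boron to carbon anti to the C–O bond, with inversion at carbon and loss of lithium carbamate. The closest known reaction type is the lithiation–borylation of enantioenriched secondary benzylic carbamates of para-oxygenated 1-arylethanols with primary alkyl pinacol boronates that carry a remote trisubstituted alkene; here it is run at two sites of one molecule. No ring is closed. Each new quaternary stereocentre is controlled only by the carbinol configuration at its own site: the chain takes the place of the former hydrogen and boron that of the former oxygen, so the R carbamate on ring A gives the R boronate and the S carbamate on ring B gives the S boronate. The step needs benzylic rather than ring lithiation, which the carbamate secures by proximity and which the bulky, poorly coordinating silyl ethers do not disturb. It needs both sites to react, which the excess of base and boronate secures, and it needs full stereospecificity, which low temperature and a non-polar ether medium secure by disfavouring reversal or ionisation of the boronate complex before the shift.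

Step 11
Reactants: 17 diaryl ether bis(tertiary pinacol boronate)
Product: 20 tris(TIPS) ether of the target, with the (3R,6E)-3,7,11-trimethyldodeca-1,6,10-trien-3-yl arm on ring A and the (3S,6E) arm on ring B, via dilithium bis(vinylboronate) complex 18 (not isolated), via bis(2-iodoethyl) pinacol boronate 19 (not isolated)
Conditions: CH2=CHLi (6 equiv; from Sn(CH=CH2)4, n-BuLi), THF, −78 °C; I2 (6 equiv), THF/MeOH, −78 °C; NaOMe (12 equiv), MeOH, −78 → 0 °C; aq. Na2S2O3 at 0 °C
Reagents that add atoms: vinyllithium, C=C[Li]
Why: Zweifel olefination: vinyllithium adds to each boron to give 18, iodine activates the vinyl group and the tertiary alkyl group shifts from boron to carbon with retention to give 19, and methoxide triggers anti elimination of boron and iodide; the electron-rich alkene of the boronate complex should react with iodine at −78 °C far faster than the isolated trisubstituted alkenes or the silylated arenes.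

Step 12
Reactants: 20 tris(TIPS) ether of the target
Product: 21 3-{2-hydroxy-5-[(3R,6E)-3,7,11-trimethyldodeca-1,6,10-trien-3-yl]phenoxy}-5-[(3S,6E)-3,7,11-trimethyldodeca-1,6,10-trien-3-yl]benzene-1,2-diol (target)
Conditions: TBAF (3.6 equiv), AcOH (3.6 equiv), THF, 0 °C → rt, Ar
Reagents that add atoms: none
Why: Fluoride-induced cleavage of aryl silyl ethers; acetic acid keeps the phenoxides protonated so the catechol is not oxidised, and nothing acidic or basic enough to affect the six alkenes or the quaternary centres is present.

## Compound list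

1 | geranyl bromide, (2E)-1-bromo-3,7-dimethylocta-2,6-diene | BrC/C=C(\C)CCC=C(C)C | starting material
2 | 2,2'-methylenebis(4,4,5,5-tetramethyl-1,3,2-dioxaborolane) | CC1(C)OB(CB2OC(C)(C)C(C)(C)O2)OC1(C)C | starting material
3 | 2-[(3E)-4,8-dimethylnona-3,7-dien-1-yl]-4,4,5,5-tetramethyl-1,3,2-dioxaborolane | CC(C)=CCC/C(C)=C/CCB1OC(C)(C)C(C)(C)O1 | intermediate
4 | 1-(3-hydroxy-4-methoxyphenyl)ethan-1-one | CC(=O)c1ccc(OC)c(O)c1 | starting material
5 | methyl 3-bromo-4,5-dimethoxybenzoate | COC(=O)c1cc(OC)c(OC)c(Br)c1 | starting material
6 | methyl 3-(5-acetyl-2-methoxyphenoxy)-4,5-dimethoxybenzoate | CC(=O)c1ccc(OC)c(Oc2cc(C(=O)OC)cc(OC)c2OC)c1 | intermediate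
7 | methyl 3-(5-acetyl-2-hydroxyphenoxy)-4,5-dihydroxybenzoate | CC(=O)c1ccc(O)c(Oc2cc(C(=O)OC)cc(O)c2O)c1 | intermediate
8 | methyl 3-[5-acetyl-2-(TIPS-oxy)phenoxy]-4,5-bis(TIPS-oxy)benzoate | CC(=O)c1ccc(O[Si](C(C)C)(C(C)C)C(C)C)c(Oc2cc(C(=O)OC)cc(O[Si](C(C)C)(C(C)C)C(C)C)c2O[Si](C(C)C)(C(C)C)C(C)C)c1 | intermediate
9 | methyl 3-{5-[(1R)-1-hydroxyethyl]-2-(TIPS-oxy)phenoxy}-4,5-bis(TIPS-oxy)benzoate | C[C@@H](O)c1ccc(O[Si](C(C)C)(C(C)C)C(C)C)c(Oc2cc(C(=O)OC)cc(O[Si](C(C)C)(C(C)C)C(C)C)c2O[Si](C(C)C)(C(C)C)C(C)C)c1 | intermediate
10 | methyl 3-{5-[(1R)-1-(Cb-oxy)ethyl]-2-(TIPS-oxy)phenoxy}-4,5-bis(TIPS-oxy)benzoate | C[C@@H](OC(=O)N(C(C)C)C(C)C)c1ccc(O[Si](C(C)C)(C(C)C)C(C)C)c(Oc2cc(C(=O)OC)cc(O[Si](C(C)C)(C(C)C)C(C)C)c2O[Si](C(C)C)(C(C)C)C(C)C)c1 | intermediate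
11 | ring B N-methoxy-N-methylamide of 10 (formed in the flask) | C[C@@H](OC(=O)N(C(C)C)C(C)C)c1ccc(O[Si](C(C)C)(C(C)C)C(C)C)c(Oc2cc(C(=O)N(C)OC)cc(O[Si](C(C)C)(C(C)C)C(C)C)c2O[Si](C(C)C)(C(C)C)C(C)C)c1 | intermediate
12 | (1R)-1-{3-[5-acetyl-2,3-bis(TIPS-oxy)phenoxy]-4-(TIPS-oxy)phenyl}ethyl N,N-di(propan-2-yl)carbamate | C[C@@H](OC(=O)N(C(C)C)C(C)C)c1ccc(O[Si](C(C)C)(C(C)C)C(C)C)c(Oc2cc(C(C)=O)cc(O[Si](C(C)C)(C(C)C)C(C)C)c2O[Si](C(C)C)(C(C)C)C(C)C)c1 | intermediate
13 | (1R)-1-{3-[5-[(1S)-1-hydroxyethyl]-2,3-bis(TIPS-oxy)phenoxy]-4-(TIPS-oxy)phenyl}ethyl N,N-di(propan-2-yl)carbamate | C[C@@H](OC(=O)N(C(C)C)C(C)C)c1ccc(O[Si](C(C)C)(C(C)C)C(C)C)c(Oc2cc([C@H](C)O)cc(O[Si](C(C)C)(C(C)C)C(C)C)c2O[Si](C(C)C)(C(C)C)C(C)C)c1 | intermediate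
14 | (1R)-1-{3-[5-[(1S)-1-(Cb-oxy)ethyl]-2,3-bis(TIPS-oxy)phenoxy]-4-(TIPS-oxy)phenyl}ethyl N,N-di(propan-2-yl)carbamate | C[C@@H](OC(=O)N(C(C)C)C(C)C)c1ccc(O[Si](C(C)C)(C(C)C)C(C)C)c(Oc2cc([C@H](C)OC(=O)N(C(C)C)C(C)C)cc(O[Si](C(C)C)(C(C)C)C(C)C)c2O[Si](C(C)C)(C(C)C)C(C)C)c1 | intermediate
15 | dilithiated biscarbamate, Li in place of each carbinol H with retention (formed in the flask) | C[C@@]([Li])(OC(=O)N(C(C)C)C(C)C)c1ccc(O[Si](C(C)C)(C(C)C)C(C)C)c(Oc2cc([C@]([Li])(C)OC(=O)N(C(C)C)C(C)C)cc(O[Si](C(C)C)(C(C)C)C(C)C)c2O[Si](C(C)C)(C(C)C)C(C)C)c1 | intermediate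
16 | dilithium bis(boronate) complex, each boron bound to the carbamate carbon, the dienyl chain and pinacol (formed in the flask) | [Li+].[Li+].C[C@@]([B-]3(CC/C=C(\C)CCC=C(C)C)OC(C)(C)C(C)(C)O3)(OC(=O)N(C(C)C)C(C)C)c1ccc(O[Si](C(C)C)(C(C)C)C(C)C)c(Oc2cc([C@]([B-]4(CC/C=C(\C)CCC=C(C)C)OC(C)(C)C(C)(C)O4)(C)OC(=O)N(C(C)C)C(C)C)cc(O[Si](C(C)C)(C(C)C)C(C)C)c2O[Si](C(C)C)(C(C)C)C(C)C)c1 | intermediate
17 | diaryl ether bis(tertiary pinacol boronate), (2R,5E)-6,10-dimethyl-2-(pinB)undeca-5,9-dien-2-yl on ring A and the (2S,5E) group on ring B, phenols as TIPS ethers | CC1(C)OB(OC1(C)C)[C@@](C)(CC/C=C(\C)CCC=C(C)C)c1ccc(O[Si](C(C)C)(C(C)C)C(C)C)c(Oc2cc([C@](C)(B3OC(C)(C)C(C)(C)O3)CC/C=C(\C)CCC=C(C)C)cc(O[Si](C(C)C)(C(C)C)C(C)C)c2O[Si](C(C)C)(C(C)C)C(C)C)c1 | intermediate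
18 | dilithium bis(vinylboronate) complex of 17 (formed in the flask) | [Li+].[Li+].C=C[B-]3(OC(C)(C)C(C)(C)O3)[C@@](C)(CC/C=C(\C)CCC=C(C)C)c1ccc(O[Si](C(C)C)(C(C)C)C(C)C)c(Oc2cc([C@](C)([B-]4(C=C)OC(C)(C)C(C)(C)O4)CC/C=C(\C)CCC=C(C)C)cc(O[Si](C(C)C)(C(C)C)C(C)C)c2O[Si](C(C)C)(C(C)C)C(C)C)c1 | intermediate
19 | bis(2-iodo-1-(pinB)ethyl) compound, each quaternary carbon bound to CH(Bpin)CH2I, boron-bearing CH centres uncontrolled (formed in the flask) | ICC(B3OC(C)(C)C(C)(C)O3)[C@@](C)(CC/C=C(\C)CCC=C(C)C)c1ccc(O[Si](C(C)C)(C(C)C)C(C)C)c(Oc2cc([C@](C)(C(CI)B4OC(C)(C)C(C)(C)O4)CC/C=C(\C)CCC=C(C)C)cc(O[Si](C(C)C)(C(C)C)C(C)C)c2O[Si](C(C)C)(C(C)C)C(C)C)c1 | intermediate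
20 | tris(TIPS) ether of the target, (3R,6E) arm on ring A and (3S,6E) arm on ring B | C=C[C@@](C)(CC/C=C(\C)CCC=C(C)C)c1ccc(O[Si](C(C)C)(C(C)C)C(C)C)c(Oc2cc([C@](C)(C=C)CC/C=C(\C)CCC=C(C)C)cc(O[Si](C(C)C)(C(C)C)C(C)C)c2O[Si](C(C)C)(C(C)C)C(C)C)c1 | intermediate
21 | 3-{2-hydroxy-5-[(3R,6E)-3,7,11-trimethyldodeca-1,6,10-trien-3-yl]phenoxy}-5-[(3S,6E)-3,7,11-trimethyldodeca-1,6,10-trien-3-yl]benzene-1,2-diol | C=C[C@@](C)(CC/C=C(\C)CCC=C(C)C)c1ccc(O)c(Oc2cc([C@](C)(C=C)CC/C=C(\C)CCC=C(C)C)cc(O)c2O)c1 | target

## Step count and least certain steps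

Total step count: 12. Longest linear sequence: 11 steps (steps 2 to 12, from 4 and 5); step 1 is a one-step branch.

Step 10 (key step). The most likely failure is incomplete deprotonation at the second electron-rich benzylic site, so that material borylated on one ring only accumulates. The second is loss of stereospecificity if a boronate complex reverts to the lithiated carbamate, or ionises at the para-oxygenated benzylic C–O bond before the 1,2-shift. Fallback, one arm at a time, setting out from 13, whose ring B carbinol is still free:
- s-BuLi (one equivalent is consumed by the hydroxyl group) and then 3 should carry out a single lithiation–borylation on ring A. This gives the ring A tertiary boronate with free ring B carbinol F1.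
- Zweifel vinylation gives the ring A trienyl carbinol F2.
- Carbamoylation as in step 9 gives the ring B monocarbamate F3.
- A second single lithiation–borylation with 3 gives the ring B tertiary boronate F4.
- A second Zweifel vinylation comes back to the route at 20.

Step 11. Formation of the boronate complex may stop short at one of the two hindered tertiary centres. Iodine or hypoiodite may also attack the trisubstituted alkenes or the arenes if the mixture warms before the reductive quench. Methoxide may begin to remove aryl silyl groups, which exposes phenoxides to iodination. Fallback without electrophilic halogen, setting out from 17: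
- (Dichloromethyl)lithium (CH2Cl2, n-BuLi, THF, −100 °C; ZnCl2) inserts a CHCl unit into each C–B bond with retention (Matteson homologation). This gives the bis(α-chloroalkyl pinacol boronate) F5.
- Buffered oxidation (NaBO3·4H2O, THF/water) gives the bis(α-quaternary aldehyde) F6.
- Wittig methylenation (Ph3P=CH2, THF, 0 °C) comes back to the route at 20.

Step 2. The bromide of 5 is electron-rich and flanked by a methoxy group, and the phenoxide of 4 is also ortho-substituted, so the coupling may be slow. Ester hydrolysis, aldol self-condensation of the acetyl group and hydrodebromination may then compete at 90 °C. Fallback by oxidative coupling at room temperature, setting out from 5: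
- Miyaura borylation (B2pin2, Pd(dppf)Cl2, KOAc, dioxane, 80 °C) gives methyl 3,4-dimethoxy-5-(pinB)benzoate F7.
- Periodate cleavage (NaIO4, NH4OAc, acetone/water) gives [2,3-dimethoxy-5-(methoxycarbonyl)phenyl]boronic acid F8.
- Chan–Lam–Evans etherification of 4 with F8 (Cu(OAc)2, pyridine, 4 Å sieves, CH2Cl2, air, rt), a coupling at divalent copper that needs neither heat nor strong base, comes back to the route at 6.

Step 1. The boron-stabilised carbanion may attack the tertiary allylic terminus (allylic transposition), or act as a base and eliminate HBr; excess tert-butoxide may also substitute the bromide. Fallback, setting out from 1: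
- Borylation with B2pin2 under zerovalent palladium catalysis (Pd2(dba)3, THF, 60 °C) gives geranyl pinacol boronate F9.
- Matteson one-carbon homologation with chloromethyllithium (BrCH2Cl, n-BuLi, THF, −78 °C → rt) comes back to the route at 3.

Step 7. Amide formation may be incomplete, the isopropyl or methyl Grignard reagent may add to the ester directly and over-add to a tertiary alcohol, or the silyl ether para to the acyl group may be attacked. Fallback through the aldehyde oxidation level, setting out from 10:
- DIBAL-H (CH2Cl2, −78 °C) gives the ring B benzylic alcohol F10.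
- MnO2 gives the ring B aldehyde F11.
- MeMgBr (THF, −78 °C) gives the ring B secondary alcohol as both epimers at the new carbinol carbon F12.
- Dess–Martin oxidation comes back to the route at 12.

## Further compounds

F1 | step 10 | ring A tertiary boronate with free ring B (S)-carbinol | CC1(C)OB(OC1(C)C)[C@@](C)(CC/C=C(\C)CCC=C(C)C)c1ccc(O[Si](C(C)C)(C(C)C)C(C)C)c(Oc2cc([C@H](C)O)cc(O[Si](C(C)C)(C(C)C)C(C)C)c2O[Si](C(C)C)(C(C)C)C(C)C)c1
F2 | step 10 | ring A trienyl compound with free ring B (S)-carbinol | C=C[C@@](C)(CC/C=C(\C)CCC=C(C)C)c1ccc(O[Si](C(C)C)(C(C)C)C(C)C)c(Oc2cc([C@H](C)O)cc(O[Si](C(C)C)(C(C)C)C(C)C)c2O[Si](C(C)C)(C(C)C)C(C)C)c1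
F3 | step 10 | ring B (S)-monocarbamate with finished ring A arm | C=C[C@@](C)(CC/C=C(\C)CCC=C(C)C)c1ccc(O[Si](C(C)C)(C(C)C)C(C)C)c(Oc2cc([C@H](C)OC(=O)N(C(C)C)C(C)C)cc(O[Si](C(C)C)(C(C)C)C(C)C)c2O[Si](C(C)C)(C(C)C)C(C)C)c1
F4 | step 10 | ring B tertiary boronate with finished ring A arm | C=C[C@@](C)(CC/C=C(\C)CCC=C(C)C)c1ccc(O[Si](C(C)C)(C(C)C)C(C)C)c(Oc2cc([C@](C)(B3OC(C)(C)C(C)(C)O3)CC/C=C(\C)CCC=C(C)C)cc(O[Si](C(C)C)(C(C)C)C(C)C)c2O[Si](C(C)C)(C(C)C)C(C)C)c1
F5 | step 11 | bis(α-chloroalkyl pinacol boronate), CHCl centres uncontrolled | ClC(B3OC(C)(C)C(C)(C)O3)[C@@](C)(CC/C=C(\C)CCC=C(C)C)c1ccc(O[Si](C(C)C)(C(C)C)C(C)C)c(Oc2cc([C@](C)(C(Cl)B4OC(C)(C)C(C)(C)O4)CC/C=C(\C)CCC=C(C)C)cc(O[Si](C(C)C)(C(C)C)C(C)C)c2O[Si](C(C)C)(C(C)C)C(C)C)c1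
F6 | step 11 | bis(α-quaternary aldehyde) | O=C[C@@](C)(CC/C=C(\C)CCC=C(C)C)c1ccc(O[Si](C(C)C)(C(C)C)C(C)C)c(Oc2cc([C@](C)(C=O)CC/C=C(\C)CCC=C(C)C)cc(O[Si](C(C)C)(C(C)C)C(C)C)c2O[Si](C(C)C)(C(C)C)C(C)C)c1
F7 | step 2 | methyl 3,4-dimethoxy-5-(4,4,5,5-tetramethyl-1,3,2-dioxaborolan-2-yl)benzoate | COC(=O)c1cc(OC)c(OC)c(B2OC(C)(C)C(C)(C)O2)c1
F8 | step 2 | [2,3-dimethoxy-5-(methoxycarbonyl)phenyl]boronic acid | COC(=O)c1cc(OC)c(OC)c(B(O)O)c1
F9 | step 1 | 2-[(2E)-3,7-dimethylocta-2,6-dien-1-yl]-4,4,5,5-tetramethyl-1,3,2-dioxaborolane | CC(C)=CCC/C(C)=C/CB1OC(C)(C)C(C)(C)O1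
F10 | step 7 | ring B hydroxymethyl compound with ring A (R)-carbamate | C[C@@H](OC(=O)N(C(C)C)C(C)C)c1ccc(O[Si](C(C)C)(C(C)C)C(C)C)c(Oc2cc(CO)cc(O[Si](C(C)C)(C(C)C)C(C)C)c2O[Si](C(C)C)(C(C)C)C(C)C)c1
F11 | step 7 | ring B aldehyde with ring A (R)-carbamate | C[C@@H](OC(=O)N(C(C)C)C(C)C)c1ccc(O[Si](C(C)C)(C(C)C)C(C)C)c(Oc2cc(C=O)cc(O[Si](C(C)C)(C(C)C)C(C)C)c2O[Si](C(C)C)(C(C)C)C(C)C)c1
F12 | step 7 | ring B 1-hydroxyethyl compound, both epimers at the new carbinol carbon, with ring A (R)-carbamate | C[C@@H](OC(=O)N(C(C)C)C(C)C)c1ccc(O[Si](C(C)C)(C(C)C)C(C)C)c(Oc2cc(C(C)O)cc(O[Si](C(C)C)(C(C)C)C(C)C)c2O[Si](C(C)C)(C(C)C)C(C)C)c1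
A1 | alternative 1 | 2-aryloxy-4-alkylcyclohex-2-en-1-one with both arms in place, ring B as bis(methoxymethyl) ether, ring CH centre unassigned | O=C1CCC([C@@](C)(C=C)CC/C=C(\C)CCC=C(C)C)C=C1Oc1cc([C@](C)(C=C)CC/C=C(\C)CCC=C(C)C)cc(OCOC)c1OCOC
A2 | alternative 1 | (3S,6E)-3-ethenyl-3,7,11-trimethyldodeca-6,10-dienal | O=CC[C@@](C)(C=C)CC/C=C(\C)CCC=C(C)C
A3 | alternative 1 | 1-{2,3-bis(methoxymethoxy)-5-[(3S,6E)-3,7,11-trimethyldodeca-1,6,10-trien-3-yl]phenoxy}but-3-en-2-one | C=CC(=O)COc1cc([C@](C)(C=C)CC/C=C(\C)CCC=C(C)C)cc(OCOC)c1OCOC
A4 | alternative 2 | tris(methoxymethyl) ether of the target | C=C[C@@](C)(CC/C=C(\C)CCC=C(C)C)c1ccc(OCOC)c(Oc2cc([C@](C)(C=C)CC/C=C(\C)CCC=C(C)C)cc(OCOC)c2OCOC)c1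
A5 | alternative 2 | bis(1,3-dioxoisoindolin-2-yl) ester of the tris(methoxymethyl)-protected diaryl ether bis(4-methylhex-5-enoic acid), R centre on ring A and S centre on ring B | C=C[C@@](C)(CCC(=O)ON3C(=O)c4ccccc4C3=O)c1ccc(OCOC)c(Oc2cc([C@](C)(C=C)CCC(=O)ON5C(=O)c6ccccc6C5=O)cc(OCOC)c2OCOC)c1
A6 | alternative 2 | (1E)-1-iodo-2,6-dimethylhepta-1,5-diene | I/C=C(\C)CCC=C(C)C
A7 | alternative 3 | 3-aryloxy-5-alkylphenol with both arms in place, ring B lacking its C2 oxygen, ring A phenol as methoxymethyl ether | C=C[C@@](C)(CC/C=C(\C)CCC=C(C)C)c1ccc(OCOC)c(Oc2cc([C@](C)(C=C)CC/C=C(\C)CCC=C(C)C)cc(O)c2)c1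
A8 | alternative 3 | (4S,7E)-1-diazo-4-ethenyl-4,8,12-trimethyl-3-methylidenetrideca-7,11-dien-2-one | [N-]=[N+]=CC(=O)C(=C)[C@](C)(C=C)CC/C=C(\C)CCC=C(C)C
A9 | alternative 3 | 2-(ethynyloxy)-1-(methoxymethoxy)-4-[(3R,6E)-3,7,11-trimethyldodeca-1,6,10-trien-3-yl]benzene | C=C[C@@](C)(CC/C=C(\C)CCC=C(C)C)c1ccc(OCOC)c(OC#C)c1
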